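The cyclohexene is numbered C1 (angeloyloxy), C2=C3 (methyl on C3), C4 (acetoxy), C5 (CH2), C6 (side chain). It is cut into C3–C4–C5, a latent ketone at C4 flanked by two α-carbons, and C6–C1–C2, a latent (E)-enal that already carries the complete side chain. An amine-catalysed Michael addition/aldol condensation ([3+3] annulation) of allyl 3-oxopentanoate with that enal closes the ring. It makes the C5–C6 bond, the C2=C3 double bond and the C6 stereocentre in one operation. The ester is then excised, C1 is oxygenated by a vinylogous Rubottom oxidation, and the C4 ketone becomes the axial acetate by Luche reduction and Mitsunobu inversion.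

Key step: step 8

Remark on the chemistry: side-chain carbons are C7 (CH–CH3), C8, C9 (CH–OAc), C10=C11. The sense of induction in steps 3, 4 and 8 is assigned from the accepted models for these catalysts; the other catalyst enantiomer would be used if a first run showed the opposite sense.

Step 1
Reactants: 1 (E)-but-2-enal; 2 2-methylprop-1-en-1-ylmagnesium bromide
Product: 3 (E)-6-methylhepta-2,5-dien-4-ol (racemic)
Conditions: THF, −78 to 0 °C; aq. NH4Cl
Reagents that add atoms: none
Why: Grignard 1,2-addition of the alkenylmagnesium reagent to the enal should give the bis-allylic alcohol; the carbinol centre needs no control because it is oxidised in step 2.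

Step 2
Reactants: 3 (E)-6-methylhepta-2,5-dien-4-ol
Product: 4 (E)-6-methylhepta-2,5-dien-4-one
Conditions: MnO2 (15 equiv), CH2Cl2, 23 °C
Reagents that add atoms: none
Why: MnO2 oxidation of an allylic alcohol should give the cross-conjugated dienone without touching the (E)-alkene.

Step 3
Reactants: 4 (E)-6-methylhepta-2,5-dien-4-one; 5 (E)-2-(3,3-diethoxyprop-1-en-1-yl)-4,4,5,5-tetramethyl-1,3,2-dioxaborolane
Product: 6 (6R,7E)-9,9-diethoxy-2,6-dimethylnona-2,7-dien-4-one
Conditions: [Rh(OH)((S)-BINAP)]2 (1.5 mol%), 1,4-dioxane/H2O (10:1), 40 °C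
Reagents that add atoms: none
Why: Hayashi–Miyaura rhodium-catalysed asymmetric 1,4-addition should deliver the alkenyl group only to the β-monosubstituted enone terminus (the β,β-dimethyl terminus is inert), with the (S)-BINAP ligand selecting the enone face that gives the (R) centre at C7.

Step 4
Reactants: 6 (6R,7E)-9,9-diethoxy-2,6-dimethylnona-2,7-dien-4-one
Product: 7 (4R,6R,7E)-9,9-diethoxy-2,6-dimethylnona-2,7-dien-4-ol
Conditions: (S)-2-methyl-CBS-oxazaborolidine (20 mol%), catecholborane (1.5 equiv), toluene, −78 °C; MeOH, aq. NaOH wash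
Reagents that add atoms: none
Why: CBS reduction of the enone, in which the alkenyl group acts as the large substituent, should give the (R)-allylic alcohol at C9 under reagent control, and catecholborane at −78 °C should leave the alkenes and the acetal alone.

Step 5
Reactants: 7 (4R,6R,7E)-9,9-diethoxy-2,6-dimethylnona-2,7-dien-4-ol
Product: 8 (4R,6R,7E)-9,9-diethoxy-2,6-dimethylnona-2,7-dien-4-yl acetate
Conditions: Ac2O, Et3N, DMAP (5 mol%), CH2Cl2, 0 to 23 °C
Reagents that add atoms: acetic anhydride, CC(=O)OC(C)=O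
Why: DMAP-catalysed acylation of the secondary allylic alcohol installs the C9 acetate of the target with retention.

Step 6
Reactants: 8 (4R,6R,7E)-9,9-diethoxy-2,6-dimethylnona-2,7-dien-4-yl acetate
Product: 9 (2E,4R,6R)-6-acetoxy-4,8-dimethylnona-2,7-dienal
Conditions: PPTS (10 mol%), acetone/H2O (10:1), 23 °C
Reagents that add atoms: water, O
Why: Mild acid hydrolysis of the allylic diethyl acetal should release the (E)-enal under conditions too weak to ionise the allylic acetate or enolise the γ-centre C7.

Step 7
Reactants: 10 methyl 3-oxopentanoate; 11 prop-2-en-1-ol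
Product: 12 allyl 3-oxopentanoate
Conditions: DMAP (5 mol%), toluene, 110 °C, 4 Å MS (MeOH removed)
Reagents that add atoms: none
Why: Transesterification of a β-keto ester (through the acylketene or acyl-DMAP pathway) should be driven to the allyl ester by removal of methanol.

Step 8
Reactants: 9 (2E,4R,6R)-6-acetoxy-4,8-dimethylnona-2,7-dienal; 12 allyl 3-oxopentanoate
Product: 14 allyl (1R,6R)-6-[(2R,4R)-4-acetoxy-6-methylhept-5-en-2-yl]-3-methyl-2-oxocyclohex-3-ene-1-carboxylate, via Michael adduct 13 (not isolated)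
Conditions: (R)-2-[bis(3,5-bis(trifluoromethyl)phenyl)(trimethylsilyloxy)methyl]pyrrolidine (10 mol%), PhCO2H (10 mol%), toluene, 23 °C; then p-TsOH·H2O (20 mol%), 40 °C
Reagents that add atoms: none
Why: The (R)-diarylprolinol silyl ether condenses with 9 to an (E)-iminium ion, the enol of 12 adds through C5 to the β-carbon C6 (Michael addition) and hydrolysis releases 13; the sulfonic acid then enolises the ethyl ketone towards C3, which attacks the aldehyde carbon C2, and dehydration of the aldol gives the conjugated C2=C3 bond. The closest known reaction type is the amine-catalysed Michael addition/aldol condensation of β-keto esters with enals to 5-substituted cyclohex-2-enones, a [3+3] annulation. The six-membered ring closes in a 6-(enolendo)-exo-trig aldol step, the only strain-free mode open to 13 because every other enol–carbonyl pairing would give a four-membered ring. C6 is set under catalyst control: the diaryl(silyloxy)methyl group shields one face of the iminium ion and the nucleophile adds to the other, which with the (R)-catalyst should give the C6 configuration of the target, whereas the ester-bearing C5 is epimerisable, settles trans to the side chain and is deleted in step 9. The step needs catalyst control to override the resident C7 centre and Michael addition to outrun γ-deprotonation of the iminium ion, which the reactive β-keto ester and the hindered tertiary C7–H should secure, and it needs the allylic acetate to survive, which is why an allyl ester and a 40 °C acid stage are used in place of a tert-butyl ester that would demand hot acid.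

Step 9
Reactants: 14 allyl (1R,6R)-6-[(2R,4R)-4-acetoxy-6-methylhept-5-en-2-yl]-3-methyl-2-oxocyclohex-3-ene-1-carboxylate
Product: 15 (5S)-5-[(2R,4R)-4-acetoxy-6-methylhept-5-en-2-yl]-2-methylcyclohex-2-en-1-one
Conditions: Pd(PPh3)4 (5 mol%), HCO2H (2 equiv), Et3N (2.5 equiv), THF, 23 °C
Reagents that add atoms: none
Why: Tsuji deallylation–decarboxylation: the unsubstituted allyl ester should ionise far faster than the hindered secondary allylic acetate next to a trisubstituted alkene, formate reduces the allylpalladium to propene, and the β-keto acid loses CO2 to leave C5 as CH2.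

Step 10
Reactants: 15 (5S)-5-[(2R,4R)-4-acetoxy-6-methylhept-5-en-2-yl]-2-methylcyclohex-2-en-1-one
Product: 17 (4S,5S)-5-[(2R,4R)-4-acetoxy-6-methylhept-5-en-2-yl]-4-hydroxy-2-methylcyclohex-2-en-1-one, via trimethylsilyl dienol ether 16 (not isolated)
Conditions: TMSOTf (1.3 equiv), Et3N (2 equiv), CH2Cl2, 0 to 23 °C; pentane, filter, concentrate; mCPBA (1.05 equiv), NaHCO3, CH2Cl2, −40 to 0 °C; aq. citric acid
Reagents that add atoms: mCPBA, OOC(=O)c1cccc(Cl)c1
Why: Soft enolisation should give the through-conjugated 1-silyloxy-1,3-diene by γ-deprotonation at C1, and vinylogous Rubottom oxidation of its electron-rich C1=C2 terminus from the face anti to the C6 side chain, followed by epoxide opening, should give the γ-hydroxy enone with C1–O trans to the side chain; the side-chain alkene, deactivated by its allylic acetate, should react much more slowly.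

Step 11
Reactants: 17 (4S,5S)-5-[(2R,4R)-4-acetoxy-6-methylhept-5-en-2-yl]-4-hydroxy-2-methylcyclohex-2-en-1-one; 18 angelic acid [(Z)-2-methylbut-2-enoic acid]
Product: 19 (1S,6S)-6-[(2R,4R)-4-acetoxy-6-methylhept-5-en-2-yl]-3-methyl-4-oxocyclohex-2-en-1-yl (Z)-2-methylbut-2-enoate
Conditions: 18, 2,4,6-trichlorobenzoyl chloride, Et3N, toluene, 23 °C; then 17, 75 °C
Reagents that add atoms: none
Why: Yamaguchi-type mixed-anhydride acylation without a nucleophilic catalyst should esterify the hindered C1 alcohol with retention and keep the (Z) geometry of the angelate, which DMAP would isomerise to the tiglate.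

Step 12
Reactants: 19 (1S,6S)-6-[(2R,4R)-4-acetoxy-6-methylhept-5-en-2-yl]-3-methyl-4-oxocyclohex-2-en-1-yl (Z)-2-methylbut-2-enoate
Product: 20 (1S,4S,6S)-6-[(2R,4R)-4-acetoxy-6-methylhept-5-en-2-yl]-4-hydroxy-3-methylcyclohex-2-en-1-yl (Z)-2-methylbut-2-enoate
Conditions: NaBH4, CeCl3·7H2O, MeOH, −78 °C
Reagents that add atoms: none
Why: Luche 1,2-reduction by axial hydride attack on the half-chair with the C6 substituent equatorial should give the pseudo-equatorial C4 alcohol cis to the side chain (as carvone gives cis-carveol), leaving the three esters untouched.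

Step 13
Reactants: 20 (1S,4S,6S)-6-[(2R,4R)-4-acetoxy-6-methylhept-5-en-2-yl]-4-hydroxy-3-methylcyclohex-2-en-1-yl (Z)-2-methylbut-2-enoate
Product: 21 (1S,4R,6S)-4-acetoxy-6-[(2R,4R)-4-acetoxy-6-methylhept-5-en-2-yl]-3-methylcyclohex-2-en-1-yl (Z)-2-methylbut-2-enoate (CNP0417294.1)
Conditions: PPh3, DIAD, AcOH, THF, 0 to 23 °C
Reagents that add atoms: acetic acid, CC(=O)O
Why: Mitsunobu reaction with acetic acid should displace the alkoxyphosphonium group by SN2 with inversion, placing the C4 acetate pseudo-axial, cis to the C1 angelate and trans to the side chain, which is the target.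

Compound list
1 | (E)-but-2-enal (crotonaldehyde) | C/C=C/C=O | starting material
2 | 2-methylprop-1-en-1-ylmagnesium bromide (THF solution) | CC(C)=C[Mg]Br | starting material
3 | (E)-6-methylhepta-2,5-dien-4-ol (racemic) | C/C=C/C(O)C=C(C)C | intermediate
4 | (E)-6-methylhepta-2,5-dien-4-one | C/C=C/C(=O)C=C(C)C | intermediate
5 | (E)-2-(3,3-diethoxyprop-1-en-1-yl)-4,4,5,5-tetramethyl-1,3,2-dioxaborolane | CCOC(OCC)/C=C/B1OC(C)(C)C(C)(C)O1 | starting material
6 | (6R,7E)-9,9-diethoxy-2,6-dimethylnona-2,7-dien-4-one | CCOC(OCC)/C=C/[C@H](C)CC(=O)C=C(C)C | intermediate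
7 | (4R,6R,7E)-9,9-diethoxy-2,6-dimethylnona-2,7-dien-4-ol | CCOC(OCC)/C=C/[C@H](C)C[C@H](C=C(C)C)O | intermediate
8 | (4R,6R,7E)-9,9-diethoxy-2,6-dimethylnona-2,7-dien-4-yl acetate | CCOC(OCC)/C=C/[C@H](C)C[C@H](C=C(C)C)OC(C)=O | intermediate
9 | (2E,4R,6R)-6-acetoxy-4,8-dimethylnona-2,7-dienal | O=C/C=C/[C@H](C)C[C@H](C=C(C)C)OC(C)=O | intermediate
10 | methyl 3-oxopentanoate | CCC(=O)CC(=O)OC | starting material
11 | prop-2-en-1-ol (allyl alcohol) | C=CCO | starting material
12 | allyl 3-oxopentanoate | CCC(=O)CC(=O)OCC=C | intermediate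
13 | allyl 2-[(3R,4R,6R)-6-acetoxy-4,8-dimethyl-1-oxonon-7-en-3-yl]-3-oxopentanoate (Michael adduct, epimers at the ester-bearing carbon) | O=CC[C@@H](C(C(=O)CC)C(=O)OCC=C)[C@H](C)C[C@H](C=C(C)C)OC(C)=O | intermediate
14 | allyl (1R,6R)-6-[(2R,4R)-4-acetoxy-6-methylhept-5-en-2-yl]-3-methyl-2-oxocyclohex-3-ene-1-carboxylate (trans; epimerisable at C1 of this name) | C1C=C(C)C(=O)[C@H](C(=O)OCC=C)[C@H]1[C@H](C)C[C@H](C=C(C)C)OC(C)=O | intermediate
15 | (5S)-5-[(2R,4R)-4-acetoxy-6-methylhept-5-en-2-yl]-2-methylcyclohex-2-en-1-one | C1C=C(C)C(=O)C[C@H]1[C@H](C)C[C@H](C=C(C)C)OC(C)=O | intermediate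
16 | (2R,4R)-6-methyl-2-[(1S)-4-methyl-5-(trimethylsilyloxy)cyclohexa-2,4-dien-1-yl]hept-5-en-4-yl acetate (linear silyl dienol ether of 15) | C1=CC(C)=C(O[Si](C)(C)C)C[C@H]1[C@H](C)C[C@H](C=C(C)C)OC(C)=O | intermediate
17 | (4S,5S)-5-[(2R,4R)-4-acetoxy-6-methylhept-5-en-2-yl]-4-hydroxy-2-methylcyclohex-2-en-1-one | O[C@@H]1C=C(C)C(=O)C[C@H]1[C@H](C)C[C@H](C=C(C)C)OC(C)=O | intermediate
18 | angelic acid, (Z)-2-methylbut-2-enoic acid | C/C=C(/C)C(=O)O | starting material
19 | (1S,6S)-6-[(2R,4R)-4-acetoxy-6-methylhept-5-en-2-yl]-3-methyl-4-oxocyclohex-2-en-1-yl (Z)-2-methylbut-2-enoate | C/C=C(/C)C(=O)O[C@@H]1C=C(C)C(=O)C[C@H]1[C@H](C)C[C@H](C=C(C)C)OC(C)=O | intermediate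
20 | (1S,4S,6S)-6-[(2R,4R)-4-acetoxy-6-methylhept-5-en-2-yl]-4-hydroxy-3-methylcyclohex-2-en-1-yl (Z)-2-methylbut-2-enoate | C/C=C(/C)C(=O)O[C@@H]1C=C(C)[C@@H](O)C[C@H]1[C@H](C)C[C@H](C=C(C)C)OC(C)=O | intermediate
21 | (1S,4R,6S)-4-acetoxy-6-[(2R,4R)-4-acetoxy-6-methylhept-5-en-2-yl]-3-methylcyclohex-2-en-1-yl (Z)-2-methylbut-2-enoate | C/C=C(/C)C(=O)O[C@@H]1C=C(C)[C@H](OC(C)=O)C[C@H]1[C@H](C)C[C@H](C=C(C)C)OC(C)=O | target

Total step count: 13. Longest linear sequence: 12 steps (steps 1–6, then 8–13); step 7 is a one-step side branch.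

Steps most likely to fail

Step 8. The acid stage may stall because the ethyl ketone enolises slowly towards C3, the hemiacetal form of 13 may dehydrate to a 4H-pyran, and the sulfonic acid may ionise the allylic acetate; in the amine stage, γ-deprotonation of the iminium ion could erode C7. The fallback sets out from 9 and 12 and comes back at 15. The Michael addition is run as before, but the crude adduct 13 is treated with Pd(PPh3)4, HCO2H and Et3N in THF instead of acid. Deallylation and decarboxylation should give the keto aldehyde (3S)-3-[(2R,4R)-4-acetoxy-6-methylhept-5-en-2-yl]-5-oxoheptanal F1, which can no longer undergo retro-Michael cleavage. F1 is then closed with dibenzylammonium trifluoroacetate in toluene at 23–50 °C (amine-salt aldol condensation, the only ring size available being six) to give enone 15 directly, so step 9 is not needed.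

Step 10. Enolisation may take the cross-conjugated course through C5, which would lead to hydroxylation at C5, and the peracid may epoxidise the side-chain alkene. The fallback sets out from 15 and comes back at 21, oxygenating C1 only after C4 is finished. Luche reduction of 15 should give the cis alcohol (1S,5S)-5-[(2R,4R)-4-acetoxy-6-methylhept-5-en-2-yl]-2-methylcyclohex-2-en-1-ol F2. Mitsunobu inversion with acetic acid then gives the acetate (1R,5S)-5-[(2R,4R)-4-acetoxy-6-methylhept-5-en-2-yl]-2-methylcyclohex-2-en-1-yl acetate F3. Allylic oxidation of the ring CH2 at C1 with Rh2(cap)4 and t-BuOOH (the secondary ring position should be preferred over the primary methyl groups and the acetoxy-bearing C–H bonds) gives the enone (1R,5S)-5-[(2R,4R)-4-acetoxy-6-methylhept-5-en-2-yl]-2-methyl-4-oxocyclohex-2-en-1-yl acetate F4. A second Luche reduction, with axial attack anti to the axial C6–H, gives the alcohol (1R,4S,5S)-5-[(2R,4R)-4-acetoxy-6-methylhept-5-en-2-yl]-4-hydroxy-2-methylcyclohex-2-en-1-yl acetate F5. Acylation of F5 with 18 under the mixed-anhydride conditions of step 11 gives 21.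

Step 13. The allylic alkoxyphosphonium ion may react by SN2′ attack at C2 or by elimination to a diene instead of clean inversion at the hindered C4. The fallback sets out from 19 and comes back at 21, setting C4 by reagent control instead of by inversion. CBS reduction of 19 with (S)-2-methyl-CBS-oxazaborolidine and catecholborane, in which the α-methyl vinyl side acts as the large group, should give the (4R)-alcohol (1S,4R,6S)-6-[(2R,4R)-4-acetoxy-6-methylhept-5-en-2-yl]-4-hydroxy-3-methylcyclohex-2-en-1-yl (Z)-2-methylbut-2-enoate F6 directly. Acetylation of F6 with Ac2O and pyridine then gives 21.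

Further compounds
F1 | step 8 | (3S)-3-[(2R,4R)-4-acetoxy-6-methylhept-5-en-2-yl]-5-oxoheptanal | O=CC[C@@H](CC(=O)CC)[C@H](C)C[C@H](C=C(C)C)OC(C)=O
F2 | step 10 | (1S,5S)-5-[(2R,4R)-4-acetoxy-6-methylhept-5-en-2-yl]-2-methylcyclohex-2-en-1-ol | C1C=C(C)[C@@H](O)C[C@H]1[C@H](C)C[C@H](C=C(C)C)OC(C)=O
F3 | step 10 | (1R,5S)-5-[(2R,4R)-4-acetoxy-6-methylhept-5-en-2-yl]-2-methylcyclohex-2-en-1-yl acetate | C1C=C(C)[C@H](OC(C)=O)C[C@H]1[C@H](C)C[C@H](C=C(C)C)OC(C)=O
F4 | step 10 | (1R,5S)-5-[(2R,4R)-4-acetoxy-6-methylhept-5-en-2-yl]-2-methyl-4-oxocyclohex-2-en-1-yl acetate | O=C1C=C(C)[C@H](OC(C)=O)C[C@H]1[C@H](C)C[C@H](C=C(C)C)OC(C)=O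
F5 | step 10 | (1R,4S,5S)-5-[(2R,4R)-4-acetoxy-6-methylhept-5-en-2-yl]-4-hydroxy-2-methylcyclohex-2-en-1-yl acetate | O[C@@H]1C=C(C)[C@H](OC(C)=O)C[C@H]1[C@H](C)C[C@H](C=C(C)C)OC(C)=O
F6 | step 13 | (1S,4R,6S)-6-[(2R,4R)-4-acetoxy-6-methylhept-5-en-2-yl]-4-hydroxy-3-methylcyclohex-2-en-1-yl (Z)-2-methylbut-2-enoate | C/C=C(/C)C(=O)O[C@@H]1C=C(C)[C@H](O)C[C@H]1[C@H](C)C[C@H](C=C(C)C)OC(C)=O
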